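**Strategy.** The target is divided at the C3–C2′ bond into a vinylogous acid (gem-diprenylated, dearomatised orcinol) and the N-acyliminium precursor 3-hydroxy-4-methoxyisoindolin-1-one. The key step zips up that γ-lactam from three components: palladium-catalysed aminocarbonylation of 2-bromo-6-methoxybenzaldehyde with CO and ammonia joins aryl carbon C7a to the new carbonyl C1, and the resulting amide nitrogen N2 closes onto the ortho formyl carbon C3. It exploits that, in the lactam ring, C1 is a carbonyl on C7a, N2 is unsubstituted and C3 stands at the aldehyde oxidation level. A chiral phosphoric acid then turns the racemic hemiaminal stereoconvergently into the (3R) Mannich product.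

Key step: step 5

Numbering used: isoindolinone C1 (C=O), N2, C3, C3a, C4 (OMe) to C7a; the cyclohexadienone ring carries primed locants, C2′ being the carbon bonded to C3.

Assumption: the sense of induction in step 6 is assigned from the usual two-point hydrogen-bonding model of BINOL-phosphoric acid catalysis. (R)-TRIP, (R)-3,3′-bis(2,4,6-triisopropylphenyl)-1,1′-binaphthyl-2,2′-diyl hydrogen phosphate, is written, and its mirror-image catalyst would be used if the model proved to deliver the 3S adduct. The target SMILES corresponds to the 3R configuration (priorities N > C2′ > C3a > H).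

Step 1
Reactants: 1 5-methylcyclohexane-1,3-dione
Product: 2 3-methoxy-5-methylcyclohex-2-en-1-one (racemic)
Conditions: MeOH, p-TsOH·H2O (cat.), 3 Å MS, reflux
Reagents that add atoms: methanol, CO
Why: Acid-catalysed enol etherification of the symmetrical cyclic 1,3-dione gives the vinylogous ester needed for Stork–Danheiser alkylation; the C5 centre is racemic and is removed as a stereocentre in step 3.

Step 2
Reactants: 2 3-methoxy-5-methylcyclohex-2-en-1-one; 3 prenyl bromide (first portion)
Product: 5 3-methoxy-5-methyl-6,6-bis(3-methylbut-2-enyl)cyclohex-2-en-1-one (racemic), via the mono-prenyl enone 4 (not isolated)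
Conditions: LiN(iPr)2 (1.1 equiv), THF, −78 °C, then prenyl bromide (1.1 equiv), −78 → 0 °C; recool, LiN(iPr)2 (1.2 equiv), then prenyl bromide (1.3 equiv), DMPU, −78 °C → rt
Reagents that add atoms: prenyl bromide (second portion of 3), CC(C)=CCBr
Why: Stork–Danheiser kinetic α′-alkylation, in which the amide base deprotonates C6 rather than C4 and the enolate is C-alkylated by the allylic bromide; a second deprotonation and a second portion of prenyl bromide in the same flask quaternise C6, so that mono- and dialkylated material converge on 5.

Step 3
Reactants: 5 3-methoxy-5-methyl-6,6-bis(3-methylbut-2-enyl)cyclohex-2-en-1-one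
Product: 7 3-methoxy-5-methyl-6,6-bis(3-methylbut-2-enyl)cyclohexa-2,4-dien-1-one, via the silyl dienol ether 6 (not isolated)
Conditions: LiN(iPr)2 (1.2 equiv), THF, −78 °C, then Me3SiCl; solvent exchange; DDQ (1.1 equiv), 2,6-lutidine, toluene, 0 °C → rt
Reagents that add atoms: none
Why: With C6 blocked the base removes the γ-proton at C4, O-silylation gives the 1-silyloxy-3-methoxy-1,3-diene, and DDQ abstracts the C5 hydride (γ,δ-dehydrogenation of a dienol ether, as in the classical conversion of 3,5-dienol ethers into 4,6-dien-3-ones), which also erases the C5 stereocentre.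

Step 4
Reactants: 7 3-methoxy-5-methyl-6,6-bis(3-methylbut-2-enyl)cyclohexa-2,4-dien-1-one
Product: 8 3-hydroxy-5-methyl-6,6-bis(3-methylbut-2-enyl)cyclohexa-2,4-dien-1-one
Conditions: 1 M HCl, THF, rt
Reagents that add atoms: water, O
Why: Acid hydrolysis of the vinylogous ester (water adds at C3 of the protonated dienone and methanol leaves) at room temperature, where the trisubstituted prenyl alkenes should survive.

Step 5
Reactants: 9 2-bromo-6-methoxybenzaldehyde; 10 carbon monoxide; 11 ammonia
Product: 13 3-hydroxy-4-methoxyisoindolin-1-one (racemic), via 2-formyl-3-methoxybenzamide 12 (not isolated)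
Conditions: Pd(OAc)2 (3 mol %), Xantphos (4 mol %), CO (5 bar), NH3 (0.5 M in 1,4-dioxane, 4 equiv), 90 °C; then 1 M HCl (aq), rt
Reagents that add atoms: none
Why: Zerovalent palladium inserts into the C–Br bond of 9, CO insertion gives the acylpalladium bromide and ammonolysis delivers amide 12 (bonds C7a–C1 and C1–N2), whose N–H then adds to the neighbouring formyl group (bond N2–C3). The closest known reaction types are the palladium-catalysed carbonylative cyclisation of 2-bromobenzaldehydes with primary amines to 3-substituted isoindolin-1-ones and the aminocarbonylation of aryl bromides with ammonia. The lactam ring closes in the 5-exo-trig mode by attack of nitrogen on the aldehyde carbon. The new stereocentre C3 is deliberately left uncontrolled (racemic hemiaminal), because step 6 ionises it and sets it afresh. The step needs carbonylative rather than direct C–N coupling and no loss of the formyl group; CO pressure and the wide-bite-angle diphosphine favour acyl formation, the position of bromine fixes C7a as the only site, and the acidic work-up returns aminal or imine forms made by excess ammonia to 13.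

Step 6
Reactants: 13 3-hydroxy-4-methoxyisoindolin-1-one; 8 3-hydroxy-5-methyl-6,6-bis(3-methylbut-2-enyl)cyclohexa-2,4-dien-1-one
Product: 15 (3R)-3-[2-hydroxy-4-methyl-5,5-bis(3-methylbut-2-enyl)-6-oxocyclohexa-1,3-dien-1-yl]-4-methoxyisoindolin-1-one, via the cyclic N-acylimine 14 (not isolated)
Conditions: (R)-TRIP (10 mol %), 4 Å MS, toluene/CH2Cl2, 0 °C → rt
Reagents that add atoms: none
Why: Chiral-phosphoric-acid-catalysed Mannich-type amidoalkylation: the acid dehydrates racemic 13 to the planar N-acylimine 14 and, hydrogen-bonded to the imine nitrogen and to the enol OH of 8, directs the only enolic CH carbon (C2′) onto one face of C3, so that both enantiomers of 13 converge on the 3R configuration set by the catalyst.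

**Compound list**

1 | 5-methylcyclohexane-1,3-dione | CC1CC(=O)CC(=O)C1 | starting material
2 | 3-methoxy-5-methylcyclohex-2-en-1-one (racemic) | COC1=CC(=O)CC(C)C1 | intermediate
3 | prenyl bromide (1-bromo-3-methylbut-2-ene) | CC(C)=CCBr | starting material
4 | 3-methoxy-5-methyl-6-(3-methylbut-2-enyl)cyclohex-2-en-1-one (racemic; trans expected to predominate) | COC1=CC(=O)C(CC=C(C)C)C(C)C1 | intermediate
5 | 3-methoxy-5-methyl-6,6-bis(3-methylbut-2-enyl)cyclohex-2-en-1-one (racemic) | COC1=CC(=O)C(CC=C(C)C)(CC=C(C)C)C(C)C1 | intermediate
6 | trimethyl{[3-methoxy-5-methyl-6,6-bis(3-methylbut-2-enyl)cyclohexa-1,3-dien-1-yl]oxy}silane (racemic) | COC1=CC(C)C(CC=C(C)C)(CC=C(C)C)C(O[Si](C)(C)C)=C1 | intermediate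
7 | 3-methoxy-5-methyl-6,6-bis(3-methylbut-2-enyl)cyclohexa-2,4-dien-1-one | COC1=CC(=O)C(CC=C(C)C)(CC=C(C)C)C(C)=C1 | intermediate
8 | 3-hydroxy-5-methyl-6,6-bis(3-methylbut-2-enyl)cyclohexa-2,4-dien-1-one (enol form of 5-methyl-6,6-diprenylcyclohex-4-ene-1,3-dione) | OC1=CC(=O)C(CC=C(C)C)(CC=C(C)C)C(C)=C1 | intermediate
9 | 2-bromo-6-methoxybenzaldehyde | COc1cccc(Br)c1C=O | starting material
10 | carbon monoxide | [C-]#[O+] | starting material
11 | ammonia | N | starting material
12 | 2-formyl-3-methoxybenzamide | COc1cccc(C(N)=O)c1C=O | intermediate
13 | 3-hydroxy-4-methoxyisoindolin-1-one (racemic) | COc1cccc2c1C(O)NC2=O | intermediate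
14 | 4-methoxy-1H-isoindol-1-one (cyclic N-acylimine) | COc1cccc2c1C=NC2=O | intermediate
15 | (3R)-3-[2-hydroxy-4-methyl-5,5-bis(3-methylbut-2-enyl)-6-oxocyclohexa-1,3-dien-1-yl]-4-methoxyisoindolin-1-one | COc1cccc2c1[C@H](C1=C(O)C=C(C)C(CC=C(C)C)(CC=C(C)C)C1=O)NC2=O | target

**Total step count:** 6. **Longest linear sequence:** 5 steps (steps 1, 2, 3, 4 and 6); step 5 is a one-step branch.

**Steps most likely to fail**

Step 5. Ammonia may coordinate and deactivate the catalyst, may condense with the aldehyde to imine oligomers that divert material, or may couple directly with the aryl bromide. Fallback: the nitrogen is introduced in a separate operation. Setting out from 9, methoxycarbonylation (Pd(OAc)2, Xantphos, CO, MeOH, Et3N, 70 °C) should give methyl 2-formyl-3-methoxybenzoate F1. Treatment of F1 with ammonia in methanol at room temperature (hemiaminal formation, lactamisation, aqueous work-up) comes back to the route at 13.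

Step 6. Facial selectivity may be poor on an N-acylimine without a 3-substituent and with the 4-methoxy group next to C3, an uncatalysed background addition may compete, and reversible ionisation of the C3–C2′ bond under acid may erode enantiomeric purity. Fallback: setting out from 13 and 8, an achiral acid (diphenyl phosphate, CH2Cl2, rt) should give the racemic adduct, racemic 3-[2-hydroxy-4-methyl-5,5-bis(3-methylbut-2-enyl)-6-oxocyclohexa-1,3-dien-1-yl]-4-methoxyisoindolin-1-one F2. Its enantiomers are then separated by preparative chromatography on a chiral stationary phase, which comes back to the route at 15; the unwanted enantiomer could be re-equilibrated under acid and recycled.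

Step 3. DDQ may attack the prenyl groups by hydride abstraction, γ-deprotonation or O-silylation may be incomplete, or the dienone may aromatise with loss of a prenyl group. Fallback: the order of hydrolysis and dehydrogenation is inverted and the double bond is made by selenoxide elimination. Setting out from 5, hydrolysis (1 M HCl, THF, rt) should give 5-methyl-4,4-bis(3-methylbut-2-enyl)cyclohexane-1,3-dione F3. Its dianion (LiN(iPr)2, 2.2 equiv, THF/DMPU, −78 °C) has hydrogen at only one γ-carbon and should react there with PhSeBr to give 5-methyl-4,4-bis(3-methylbut-2-enyl)-6-(phenylselanyl)cyclohexane-1,3-dione F4. Oxidation (NaIO4, THF/H2O, 0 °C → rt) and syn-elimination of the selenoxide towards the C5 hydrogen comes back to the route at 8.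

**Further compounds**

F1 | step 5 | methyl 2-formyl-3-methoxybenzoate | COC(=O)c1cccc(OC)c1C=O
F2 | step 6 | racemic 3-[2-hydroxy-4-methyl-5,5-bis(3-methylbut-2-enyl)-6-oxocyclohexa-1,3-dien-1-yl]-4-methoxyisoindolin-1-one | COc1cccc2c1C(C1=C(O)C=C(C)C(CC=C(C)C)(CC=C(C)C)C1=O)NC2=O
F3 | step 3 | 5-methyl-4,4-bis(3-methylbut-2-enyl)cyclohexane-1,3-dione (racemic) | CC1CC(=O)CC(=O)C1(CC=C(C)C)CC=C(C)C
F4 | step 3 | 5-methyl-4,4-bis(3-methylbut-2-enyl)-6-(phenylselanyl)cyclohexane-1,3-dione (racemic) | CC1C([Se]c2ccccc2)C(=O)CC(=O)C1(CC=C(C)C)CC=C(C)C
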